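The amounts in the recipes below are equal for larch, cedar, elm and alder, 1.50 equiv of first nucleophile and 2.50 equiv of second nucleophile per starting material, so elm and alder differ from larch in when one nucleophile goes in.

| flask | starting material | first nucleophile | second nucleophile | capture agent | remark | time |
|---|---|---|---|---|---|---|
| alpha | 0.020 M | 1.5 equiv | 2.5 equiv | 0.020 M | run made earlier |  |
| beta | 0.013 M | 1.5 equiv | 2.5 equiv | 0.020 M | run made earlier |  |
| gamma | 0.030 M | 1.5 equiv | 2.5 equiv | 0.020 M | run made earlier |  |
| larch | 0.020 M | 1.50 equiv | 2.50 equiv | 0.0200 M | everything together in a closed stirred flask, run for 30 h | 30 h |
| cedar | 0.020 M | 1.50 equiv | 2.50 equiv | 0.0200 M | one stirred flow tank at steady state, fed with the mixture as stated, mean residence time 30 h |  |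
| elm | 0.020 M | 1.50 equiv (fed, over 24.0 h) | 2.50 equiv | 0.0200 M | a stirred flask in which first nucleophile is dosed at a steady rate over 24.0 h without added volume, worked up at 30 h | 30 h |
| alder | 0.020 M | 1.50 equiv | 2.50 equiv (fed, over 24.0 h) | 0.0200 M | all but second nucleophile at the start; second nucleophile goes in evenly over 24.0 h, the run ends at 30 h | 30 h |

| run | time / h | target / % | other capture product / % |
|---|---|---|---|
| alpha | 2.50 | 2.6 | 0 |
| alpha | 6.00 | 5.1 | 0.4 |
| alpha | 12.0 | 14.0 | 3.8 |
| alpha | 30.0 | 29.0 | 2.6 |
| beta | 2.50 | 2.5 | 1.1 |
| beta | 6.00 | 6.7 | 0.7 |
| beta | 12.0 | 12.6 | 1.2 |
| beta | 30.0 | 29.4 | 2.1 |
| gamma | 4.00 | 2.8 | 1.2 |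
| gamma | 10.0 | 9.2 | 0.1 |
| gamma | 20.0 | 20.0 | 2.2 |
| gamma | 30.0 | 29.9 | 2.7 |

(each reading ± 1 percentage point)

- the stated concentrations are those of everything mixed, before any reaction; amounts are the same in each set-up
- the earlier runs were read with a standard deviation of 1 percentage point
- reactions considered so far: starting material -> open intermediate; first nucleophile + open intermediate -> target; second nucleophile + open intermediate -> other capture product; open intermediate + capture agent -> trapped intermediate; 2 second nucleophile -> homo dimer
- the feed brings no volume worth counting
- the earlier runs were made in a closed, stirred flask

1. the set-up with the highest share of target in all that became target or other capture product or trapped intermediate, at the outlet or at the end ("none" if the first two lie within 2 percentage points) (larch / cedar / elm / alder / none)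
2. share of target in all that became target or other capture product or trapped intermediate, at the outlet or at the end, larch
3. share of target in all that became target or other capture product or trapped intermediate, at the outlet or at the end, cedar
4. share of target in all that became target or other capture product or trapped intermediate, at the outlet or at the end, elm
5. share of target in all that became target or other capture product or trapped intermediate, at the outlet or at the end, alder

Follow one molecule of open intermediate: it stands at a fork, and its chance of becoming target is the first nucleophile's amount set against the second nucleophile's, weighted. The last readings of alpha, beta and gamma sum to 88.3% target and 7.40% other capture product. Scaled by the charges, they give 0.0503 as the fork ratio, other capture product formed per target at equal amounts of the two nucleophiles, the selectivity factor. It is a reading, with the scatter of its readings, and this reckoning sets the capture agent aside.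

For larch and cedar, taking the charged amounts, the chance is 92.3%. But elm starts without first nucleophile, so by this reckoning its fork stands even at 2.01 h, when the dosed amount equals the fork ratio times the second nucleophile. Averaging the chance over an even opening of starting material, as the steady rise of the target readings suggests, gives 81.3% for elm. Alder starts without second nucleophile, so this reckoning places its chance above those of the other flasks.

The forecast gives 87% for larch, 86% for cedar, 70% for elm and 91% for alder, with alder best. On elm it says “is starved early”, and its number lies below the reckoning here.

The flasks give 89.8% for larch, 89.8% for cedar, 79.6% for elm and 92.9% for alder, so alder is best. At 30.0 h elm holds 6.03% other capture product, more than the 3.01% in larch.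

    starting material → open intermediate (k = 3.77 × 10⁻⁶ /s)
    first nucleophile + open intermediate → target (k = 0.0133 /M/s)
    second nucleophile + open intermediate → other capture product (k = 8.47 × 10⁻⁴ /M/s)
    open intermediate + capture agent → trapped intermediate (k = 2.04 × 10⁻⁴ /M/s)
    2 second nucleophile → homo dimer (k = 2.86 × 10⁻⁵ /M/s)

In alder the second nucleophile averages 1.50 as fed, ignoring its losses, so the fork ratio gives 95.2% against the computed 92.9%.

With 6.00 equiv of first nucleophile in alder, the same ratio gives 98.8%. The computed flask gives 98.3%.

The readings were generated by integration from invented constants; scatter was added.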